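**Remark on the chemistry:** the carbinol carbon of the target carries two identical CH2OC(=O)CH(CH3)2 arms and the SMILES has no stereodescriptor, so the compound is achiral; "single enantiomer" is read as the one constitution given, and no stereocontrol is needed.

## Retrosynthetic overview

1. Feature: carbon C2 of the propane chain is bonded to ring carbon C1 of the 2-methoxy-4-methylphenyl (benzene) ring, to OH and to two identical CH2O groups (C1 and C3). It is therefore not a stereocentre and is a latent ester carbonyl carbon.
2. Disconnections, in retrosynthetic order: (a) the two primary O–C(=O) bonds (O-acylation); (b) the two CH2–O bonds, traced back to CH2–Si (Tamao oxidation); (c) key: both C2–CH2 bonds, traced back to one ester carbonyl and two silylmethyl nucleophiles.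
3. Forward: chlorosilane 1 gives Grignard reagent 2; benzoate 3 takes up two equivalents of 2 as cerium reagent 4, through ketone 5, to give bis-silyl carbinol 6; 6 gives triol 7; 7 with isobutyryl chloride 8 gives target 9.
4. Rings: none is formed; the benzene ring is bought with ester 3.

Key step: step 2

## Route

Step 1
Reactants: 1 (chloromethyl)isopropoxydimethylsilane
Product: 2 [(isopropoxydimethylsilyl)methyl]magnesium chloride (kept as a titrated THF solution)
Conditions: Mg turnings, cat. BrCH2CH2Br, THF, rt → gentle reflux, then rt
Reagents that add atoms: magnesium, [Mg]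
Why: Grignard formation by insertion of magnesium into the C–Cl bond of the α-silyl chloride, a standard preparation in which the hindered Si–O-isopropyl group is not displaced by the reagent.

Step 2
Reactants: 3 methyl 2-methoxy-4-methylbenzoate; 2 [(isopropoxydimethylsilyl)methyl]magnesium chloride (3.5 equiv)
Product: 6 1,3-bis(isopropoxydimethylsilyl)-2-(2-methoxy-4-methylphenyl)propan-2-ol, via silylmethylcerium reagent 4 (not isolated), via α-silyl ketone 5 (not isolated)
Conditions: anhydrous CeCl3 (3.5 equiv), 2, THF, −78 °C, 1 h; then 3, −78 → 0 °C; pH 7 phosphate buffer quench, Celite filtration; crude 6 taken on without silica gel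
Reagents that add atoms: compound 2 (two equivalents), CC(C)O[Si](C)(C)C[Mg]Cl
Why: Transmetallation of 2 with cerium trichloride should give the oxophilic, weakly basic reagent 4, which adds to the ester carbonyl of 3; the tetrahedral intermediate loses methoxide to give ketone 5, which is more electrophilic than 3 and takes a second equivalent to give the tertiary alkoxide of 6, so both C2–CH2 bonds form in one operation. The closest known reaction types are the double addition of (trimethylsilyl)methyl cerium reagents to esters and the carbonyl addition of this alkoxysilylmethyl Grignard reagent as a hydroxymethyl anion equivalent. No ring closes and no stereocentre forms, because C2 ends with two identical CH2Si arms. The step needs addition to win over enolisation of 5, whose α-protons are acidified by both C=O and Si; the low basicity of the cerium reagent and chelation by the ortho-methoxy group should secure this. It also needs the β-silyl alkoxide not to undergo Peterson elimination, which the covalent Mg/Ce–O bond at or below 0 °C and a neutral work-up without silica gel should secure, since the electron-rich benzylic carbinol would ionise under acid.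

Step 3
Reactants: 6 1,3-bis(isopropoxydimethylsilyl)-2-(2-methoxy-4-methylphenyl)propan-2-ol
Product: 7 2-(2-methoxy-4-methylphenyl)propane-1,2,3-triol
Conditions: 30% aq. H2O2 (excess), KF, KHCO3, MeOH/THF 1:1, rt → 40 °C; then aq. Na2S2O3, EtOAc extraction with salting out
Reagents that add atoms: hydrogen peroxide, OO
Why: Tamao oxidation, in which the fluoride-activated alkoxysilane takes up hydroperoxide and each CH2 group migrates from Si to O to give the primary alcohol after hydrolysis, while the bicarbonate buffer should keep the tertiary β-hydroxysilane from Peterson elimination and neither the arene nor the tertiary alcohol is oxidised.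

Step 4
Reactants: 7 2-(2-methoxy-4-methylphenyl)propane-1,2,3-triol; 8 isobutyryl chloride (2.3 equiv)
Product: 9 2-hydroxy-2-(2-methoxy-4-methylphenyl)propane-1,3-diyl bis(2-methylpropanoate) (target)
Conditions: iPrCOCl, pyridine, CH2Cl2, −20 → 0 °C (no DMAP)
Reagents that add atoms: isobutyryl chloride 8, CC(C)C(=O)Cl
Why: O-acylation by nucleophilic acyl substitution, in which the two equivalent primary hydroxyls should react far faster than the tertiary benzylic hydroxyl shielded by the ortho-methoxyaryl ring and two CH2 groups, so the tertiary OH stays free without an acyl-transfer catalyst at low temperature.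

## Compound list

1 | (chloromethyl)isopropoxydimethylsilane | CC(C)O[Si](C)(C)CCl | starting material
2 | [(isopropoxydimethylsilyl)methyl]magnesium chloride | CC(C)O[Si](C)(C)C[Mg]Cl | intermediate
3 | methyl 2-methoxy-4-methylbenzoate | COc1cc(C)ccc1C(=O)OC | starting material
4 | dichloro[(isopropoxydimethylsilyl)methyl]cerium (formal composition of the Grignard/CeCl3 reagent) | CC(C)O[Si](C)(C)C[Ce](Cl)Cl | intermediate
5 | 2-(isopropoxydimethylsilyl)-1-(2-methoxy-4-methylphenyl)ethan-1-one | COc1cc(C)ccc1C(=O)C[Si](C)(C)OC(C)C | intermediate
6 | 1,3-bis(isopropoxydimethylsilyl)-2-(2-methoxy-4-methylphenyl)propan-2-ol | COc1cc(C)ccc1C(O)(C[Si](C)(C)OC(C)C)C[Si](C)(C)OC(C)C | intermediate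
7 | 2-(2-methoxy-4-methylphenyl)propane-1,2,3-triol | COc1cc(C)ccc1C(O)(CO)CO | intermediate
8 | isobutyryl chloride (2-methylpropanoyl chloride) | CC(C)C(=O)Cl | starting material
9 | 2-hydroxy-2-(2-methoxy-4-methylphenyl)propane-1,3-diyl bis(2-methylpropanoate) | COc1cc(C)ccc1C(O)(COC(=O)C(C)C)COC(=O)C(C)C | target

## Step count and risks

Total steps: 4. Longest linear sequence: 4 steps (1 → 2 → 6 → 7 → 9); ester 3 and acid chloride 8 are purchased.

**Step 2 (highest risk).** Enolisation of the α-silyl ketone intermediate by the organometallic may compete with the second addition and, after loss of silicon on work-up, stop the sequence at mono-addition. Peterson elimination of the tertiary β-silyl alkoxide may also set in if the mixture warms or meets acid. The fallback sets out from 3 and returns at 7 with a silicon-free hydroxymethyl anion equivalent. Ester 3 would be treated in THF at −78 °C with benzyloxymethyllithium, generated from tributyl(benzyloxymethyl)stannane and n-butyllithium, to give by double addition 1,3-bis(benzyloxy)-2-(2-methoxy-4-methylphenyl)propan-2-ol F1. Hydrogenolysis of both benzyl ethers (H2, Pd/C, EtOAc, rt, neutral) would then give triol 7, with no Peterson pathway available.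

**Step 3.** Fluoride- or base-induced Peterson elimination of the tertiary benzylic β-hydroxysilane may outrun the Si→O migration, and the water-soluble triol may be lost on extraction. The fallback sets out from 6 and returns at 7 by making the elimination deliberate. Carbinol 6 would be treated with KH in THF at 0 °C to give isopropoxydimethyl[2-(2-methoxy-4-methylphenyl)prop-2-en-1-yl]silane F2, which no longer has a β-hydroxyl. Tamao oxidation of this allylic alkoxysilane (H2O2, KF, KHCO3, MeOH/THF) would give 2-(2-methoxy-4-methylphenyl)prop-2-en-1-ol F3. Upjohn dihydroxylation of the 1,1-disubstituted alkene (cat. OsO4, NMO, acetone/water) would then give triol 7.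

**Step 4.** Discrimination between the hydroxyls may break down when the reaction is pushed to complete bis-acylation: acylation may creep onto the tertiary hydroxyl, the reaction may stall at the monoester, or the liberated acid may ionise the electron-rich benzylic carbinol. The fallback sets out from 7 and returns at 9 through a protecting-group detour.
- Triol 7 would be persilylated (TESOTf, 2,6-lutidine, CH2Cl2, −78 → 0 °C) to 2-(2-methoxy-4-methylphenyl)-1,2,3-tris(triethylsilyloxy)propane F4.
- The two primary silyl ethers would be removed selectively under mild acid (cat. PPTS, MeOH/CH2Cl2, 0 °C) to give 2-(2-methoxy-4-methylphenyl)-2-(triethylsilyloxy)propane-1,3-diol F5.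
- With the tertiary oxygen blocked, exhaustive acylation (isobutyryl chloride, pyridine, DMAP, CH2Cl2) would give 2-(2-methoxy-4-methylphenyl)-2-(triethylsilyloxy)propane-1,3-diyl bis(2-methylpropanoate) F6.
- Desilylation with HF·pyridine in THF/pyridine would release target 9.

## Further compounds

F1 | step 2 | 1,3-bis(benzyloxy)-2-(2-methoxy-4-methylphenyl)propan-2-ol | COc1cc(C)ccc1C(O)(COCc1ccccc1)COCc1ccccc1
F2 | step 3 | isopropoxydimethyl[2-(2-methoxy-4-methylphenyl)prop-2-en-1-yl]silane | COc1cc(C)ccc1C(=C)C[Si](C)(C)OC(C)C
F3 | step 3 | 2-(2-methoxy-4-methylphenyl)prop-2-en-1-ol | COc1cc(C)ccc1C(=C)CO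
F4 | step 4 | 2-(2-methoxy-4-methylphenyl)-1,2,3-tris(triethylsilyloxy)propane | COc1cc(C)ccc1C(O[Si](CC)(CC)CC)(CO[Si](CC)(CC)CC)CO[Si](CC)(CC)CC
F5 | step 4 | 2-(2-methoxy-4-methylphenyl)-2-(triethylsilyloxy)propane-1,3-diol | COc1cc(C)ccc1C(O[Si](CC)(CC)CC)(CO)CO
F6 | step 4 | 2-(2-methoxy-4-methylphenyl)-2-(triethylsilyloxy)propane-1,3-diyl bis(2-methylpropanoate) | COc1cc(C)ccc1C(O[Si](CC)(CC)CC)(COC(=O)C(C)C)COC(=O)C(C)C
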